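## Retrosynthetic overview
1. The target is an isomer of an endo-7-prenyl bicyclo[3.3.1]nonane-2,4,9-trione. The last step cuts C3–C2' and C3'–C2''. The enolate carbon C3 is oxidised to an electrophilic dioxo radical (an enolonium equivalent) and is attacked by the nucleophilic CH of the C7 prenyl group. The final radical takes up H and becomes the isopropyl group.
2. That bicycle is an isomer of a monocyclic dearomatised acylphloroglucinol. Cut C1–C8, formed by photochemical proton transfer to an isopropenyl group followed by collapse on C1.
3. Ring A: cut C3–C4 and C1–C9. It comes from a double Claisen union of a geranyl(lavandulyl)malonate with the dianion of prenylated isobutyrylacetone, so prenyl and geranyl sites are never in competition.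
4. The malonate comes from dimethyl malonate, geranyl bromide and (S)-lavandulyl iodide. The iodide, obtained by lipase resolution, is the only source of chirality.
5. Order of ring formation: ring A, ring B, the seven-membered bridge (homoadamantane), then the cyclopentane.

Assumption and locants: lavandulol is bought as the racemate. Locants are C1 (acyl-bearing), C2–C4 (C3 central), C5 (geranyl-bearing), C6H2, C7H, C8Me2, C9 (bridging C=O), C1'–C3' for the prenyl on C7, and C1''–C3'' for the prenyl on C3.

## Route

Step 1
Reactants: 1 (±)-lavandulol
Product: 3 (S)-lavandulol, via (S)-lavandulyl hydrogen succinate 2 (not isolated)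
Conditions: porcine pancreatic lipase, succinic anhydride (0.5 equiv), Et2O, rt, stopped at about 40% conversion; extract into 2 M NaOH, rt, 2 h; extract 3 with Et2O (aqueous layer neutralised with HCl); one repeat pass to reach ≥98% ee
Reagents that add atoms: none
Why: Enzymatic kinetic resolution; the lipase acylates the (S)-alcohol faster, the acidic half-ester is pulled into base away from the (R)-alcohol and saponified there, and this fixes C7, from which every other stereocentre is relayed.

Step 2
Reactants: 3 (S)-lavandulol
Product: 4 (S)-lavandulyl iodide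
Conditions: I2, PPh3, imidazole, CH2Cl2, 0 °C to rt
Reagents that add atoms: iodine, II
Why: Garegg–Samuelsson (Appel-type) iodination is an SN2 reaction at the CH2 group, so the adjacent stereocentre and both alkenes are untouched.

Step 3
Reactants: 5 dimethyl malonate, 4 (S)-lavandulyl iodide
Product: 6 dimethyl 2-[(R)-lavandulyl]malonate
Conditions: NaH, THF–DMF, 0 °C; then 4, 60 °C
Reagents that add atoms: none
Why: Malonic ester alkylation; the soft enolate displaces the β-branched primary iodide by SN2, and the sluggish electrophile is used first while the nucleophile is still unhindered.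

Step 4
Reactants: 6 dimethyl 2-[(R)-lavandulyl]malonate, 7 geranyl bromide
Product: 8 dimethyl 2-geranyl-2-[(R)-lavandulyl]malonate
Conditions: NaH, THF, 0 °C; then 7, rt
Reagents that add atoms: none
Why: The second malonate alkylation uses a reactive allylic bromide (SN2, E-alkene retained) to build the C5 quaternary carbon, which is still prochiral because it carries two equal esters.

Step 5
Reactants: 9 5-methylhexane-2,4-dione, 10 prenyl bromide
Product: 11 2,9-dimethyldec-8-ene-3,5-dione
Conditions: LDA (2.1 equiv), THF, −78 to 0 °C; then 10, −78 °C to rt; aq HCl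
Reagents that add atoms: none
Why: Hauser–Harris γ-alkylation; the β-diketone dianion reacts only at its last-formed, most nucleophilic terminal CH2 carbanion.

Step 6
Reactants: 8 dimethyl 2-geranyl-2-[(R)-lavandulyl]malonate, 11 2,9-dimethyldec-8-ene-3,5-dione
Product: 13 6-geranyl-3,5-dihydroxy-2-isobutyryl-6-[(R)-lavandulyl]-4-prenylcyclohexa-2,4-dien-1-one, via acyclic trioxo ester 12 (not isolated)
Conditions: 11 (2.2 equiv), LDA (4.5 equiv), THF, −78 to 0 °C; add 8; 0 to 50 °C, 12 h; aq HCl
Reagents that add atoms: none
Why: Harris-type acylation of the diketone dianion (C3 on one ester) followed by Dieckmann closure (C1 on the other ester), driven by the very acidic product, places prenyl, geranyl and acyl unambiguously; the two esters are diastereotopic without bias, so C5 forms as a 1:1 pair of epimers that is carried on, and only the drawn epimer is productive.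

Step 7
Reactants: 13 6-geranyl-3,5-dihydroxy-2-isobutyryl-6-[(R)-lavandulyl]-4-prenylcyclohexa-2,4-dien-1-one
Product: 14 5-geranyl-4-hydroxy-1-isobutyryl-8,8-dimethyl-3,7-diprenylbicyclo[3.3.1]non-3-ene-2,9-dione (7-prenyl endo)
Conditions: hν (365 nm LED), degassed toluene (5 mM), 0 °C
Reagents that add atoms: none
Why: Excited-state intramolecular proton-transfer photocyclisation, the reaction type that turns dearomatised benzoylphloroglucinols into type A cores; the excited acyl–enol chelate hands its proton to the nearby isopropenyl CH2 and C8 collapses on the adjacent C1 instead of the ground-state-preferred C3, C1 can only form cis to the C5–C6 tether, and in the drawn C5 epimer this forces the C7 prenyl endo (the other epimer gives the exo isomer, removed on silica).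

Step 8
Reactants: 14 5-geranyl-4-hydroxy-1-isobutyryl-8,8-dimethyl-3,7-diprenylbicyclo[3.3.1]non-3-ene-2,9-dione (7-prenyl endo)
Product: 18 CNP0379246.1, via C3 dioxo radical 15 (not isolated), via C3' tertiary radical 16 (not isolated), via C3'' tertiary radical 17 (not isolated)
Conditions: 2,4,5,6-tetra(carbazol-9-yl)isophthalonitrile (2 mol %), 2,4,6-triisopropylbenzenethiol (10 mol %), Bu4N[(BuO)2PO2] (10 mol %), PhCF3 (10 mM), 456 nm LED, Ar, 25 °C
Reagents that add atoms: none
Why: Proposed new method: the catalytic phosphate keeps a little of 14 as its enolate, which the excited cyanoarene oxidises by one electron to the electrophilic 2-alkyl-1,3-dioxo radical 15, so the normally nucleophilic C3 acts as an enolonium equivalent and is attacked by the nucleophilic CH terminus C2' of the endo prenyl group held above it (7-exo, closes the homoadamantane, 16); the tertiary radical then closes 5-exo on the C3 prenyl group (17) and takes H from the thiol, whose thiyl radical is reduced by the catalyst radical anion and reprotonated by fresh 14, giving a redox-neutral isomerisation that installs the isopropyl group directly and leaves the geranyl alkenes alone (5-exo attack of C3 on the bridgehead geranyl group is geometrically impossible in the bicycle); C3 is fixed by the cage, C2' is expected from Curtin–Hammett selection (addition of the stabilised radical is reversible, and only the adduct with CMe2 on the C2 flank matches the twist that the C8 gem-dimethyl group imposes on the C7–C1'–C2'–C3 bridge, so only it has the small C1''–C3–C2'–C3' dihedral needed for fast 5-exo closure), and C2'' follows the Beckwith–Houk chair (CMe2 radical trans to C1'); the closest known reaction types are Mn(OAc)3-mediated oxidative radical cyclisation of 1,3-dicarbonyls onto alkenes and photoredox/thiol redox-neutral hydrofunctionalisation of alkenes.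

## Compound list
1 | (±)-lavandulol (2-isopropenyl-5-methylhex-4-en-1-ol, racemic) | CC(C)=CCC(CO)C(C)=C | starting material
2 | (S)-lavandulyl hydrogen succinate | OC(=O)CCC(=O)OC[C@H](C(C)=C)CC=C(C)C | intermediate
3 | (S)-lavandulol | OC[C@H](C(C)=C)CC=C(C)C | intermediate
4 | (S)-lavandulyl iodide | IC[C@H](C(C)=C)CC=C(C)C | intermediate
5 | dimethyl malonate | COC(=O)CC(=O)OC | starting material
6 | dimethyl 2-[(R)-lavandulyl]malonate (stereocentre spatially unchanged from 3) | COC(=O)C(C[C@H](C(C)=C)CC=C(C)C)C(=O)OC | intermediate
7 | geranyl bromide (E) | CC(C)=CCC/C(C)=C/CBr | starting material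
8 | dimethyl 2-geranyl-2-[(R)-lavandulyl]malonate | COC(=O)C(C/C=C(\C)CCC=C(C)C)(C[C@H](C(C)=C)CC=C(C)C)C(=O)OC | intermediate
9 | 5-methylhexane-2,4-dione | CC(C)C(=O)CC(C)=O | starting material
10 | prenyl bromide | CC(C)=CCBr | starting material
11 | 2,9-dimethyldec-8-ene-3,5-dione | CC(C)C(=O)CC(=O)CCC=C(C)C | intermediate
12 | methyl 2-geranyl-2-[(R)-lavandulyl]-8-methyl-3,5,7-trioxo-4-prenylnonanoate (productive C2 epimer; C4 labile) | COC(=O)[C@](C/C=C(\C)CCC=C(C)C)(C[C@H](C(C)=C)CC=C(C)C)C(=O)C(CC=C(C)C)C(=O)CC(=O)C(C)C | intermediate
13 | 6-geranyl-3,5-dihydroxy-2-isobutyryl-6-[(R)-lavandulyl]-4-prenylcyclohexa-2,4-dien-1-one (seen from the geranyl CH2, C(OH)=, C=O and lavandulyl CH2 run clockwise) | CC(C)C(=O)C1=C(O)C(CC=C(C)C)=C(O)[C@@](C/C=C(\C)CCC=C(C)C)(C[C@H](C(C)=C)CC=C(C)C)C1=O | intermediate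
14 | 5-geranyl-4-hydroxy-1-isobutyryl-8,8-dimethyl-3,7-diprenylbicyclo[3.3.1]non-3-ene-2,9-dione (7-prenyl endo, syn to the C2–C4 bridge; H7 exo) | CC(C)C(=O)[C@@]12C(=O)C(CC=C(C)C)=C(O)[C@@](C/C=C(\C)CCC=C(C)C)(C[C@@H](CC=C(C)C)C1(C)C)C2=O | intermediate
15 | C3 dioxo radical of 14 | CC(C)C(=O)[C@@]12C(=O)[C](CC=C(C)C)C(=O)[C@@](C/C=C(\C)CCC=C(C)C)(C[C@@H](CC=C(C)C)C1(C)C)C2=O | intermediate
16 | homoadamantane C3' tertiary radical (C3–C2' formed, CMe2 on the C2 flank) | CC(C)=CCC/C(C)=C/C[C@@]12C[C@H]3C[C@H]([C](C)C)[C@@](CC=C(C)C)(C1=O)C(=O)[C@@](C(=O)C(C)C)(C2=O)C3(C)C | intermediate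
17 | tetracyclic C3'' tertiary radical (cyclopentane closed) | CC(C)=CCC/C(C)=C/C[C@@]12C[C@H]3C[C@@H]4C(C)(C)[C@@H]([C](C)C)C[C@]4(C1=O)C(=O)[C@@](C(=O)C(C)C)(C2=O)C3(C)C | intermediate
18 | CNP0379246.1 (geranyl, isobutyryl homoadamantane trione with fused isopropyl-dimethylcyclopentane) | CC(C)=CCC/C(C)=C/C[C@@]12C[C@H]3C[C@@H]4C(C)(C)[C@@H](C(C)C)C[C@]4(C1=O)C(=O)[C@@](C(=O)C(C)C)(C2=O)C3(C)C | target

## Step count and weak points
Total steps: 8. Longest linear sequence: 7 (steps 1, 2, 3, 4, 6, 7, 8).

**Step 8 is the most likely to fail.**
- The photoredox/thiol isomerisation has no direct precedent on a hindered 2-alkyl-1,3-diketone.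
- The thiol may quench radical 16 before the second ring closes.
- The required adduct carries CMe2 on the more crowded C2/C8 flank, where a methyl–methyl contact with C8 could tip the selection to the C4 flank and give the C2' epimer. The fallback below does not correct this selectivity.
- Fallback: set out from 14 and use a stoichiometric oxidative ending in place of the redox-neutral one. Mn(OAc)3·2H2O (2.2 equiv) and Cu(OAc)2 (1 equiv) in degassed AcOH at rt run the same two ring closures. The last radical is oxidised to the less substituted alkene, giving the isopropenyl cage compound F1. H2 (1 atm) over RhCl(PPh3)3 in benzene then saturates only this 1,1-disubstituted alkene beside the two trisubstituted geranyl alkenes. The fallback returns to the route at 18.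

**Step 7 is the second most likely to fail.**
- The aliphatic acyl chromophore may transfer its proton poorly.
- The ion pair may close on oxygen.
- The endo closure has to pass through a crowded transition state.
- Fallback: set out from 13 and use a ground-state cation with C3 switched off. Pivaloyl chloride and Et3N acylate the free, non-chelated 4-OH to give the monocyclic 4-O-pivalate F2. Its C3 is no longer a good nucleophile, so formic acid at 0 °C protonates the isopropenyl group and the chelated enol closes through C1 to the bicyclic enol pivalate F3. K2CO3 in MeOH removes the pivalate. The fallback returns to the route at 14.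

**Step 6 is the third most likely to fail.**
- Both esters of 8 are neopentyl-like.
- The triketo ester 12 may lactonise to a pyranone instead of closing on carbon.
- Fallback: set out from 4 and build ring A from an arene instead. Purchased phlorisobutyrophenone F4 is C-alkylated with 4 (LiHMDS, THF) to the 3-lavandulyl arene F5. Prenyl bromide 10 (LiHMDS) fills the last free ring position to give the 3-lavandulyl-5-prenyl arene F6. Geranyl bromide 7 (LiHMDS, THF, 0 °C) then alkylates with dearomatisation. The fallback returns to the route at 13.
- Price of this fallback: about half of the alkylation goes to the prenyl-bearing carbon. That isomer cannot form the bicycle in step 7 and is removed there.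

## Further compounds
F1 | step 8 | isopropenyl analogue of 18 (isopropenyl in place of isopropyl on C2'') | CC(C)=CCC/C(C)=C/C[C@@]12C[C@H]3C[C@@H]4C(C)(C)[C@@H](C(C)=C)C[C@]4(C1=O)C(=O)[C@@](C(=O)C(C)C)(C2=O)C3(C)C
F2 | step 7 | 4-O-pivalate of 13 | CC(C)C(=O)C1=C(O)C(CC=C(C)C)=C(OC(=O)C(C)(C)C)[C@@](C/C=C(\C)CCC=C(C)C)(C[C@H](C(C)=C)CC=C(C)C)C1=O
F3 | step 7 | 4-O-pivalate of 14 | CC(C)C(=O)[C@@]12C(=O)C(CC=C(C)C)=C(OC(=O)C(C)(C)C)[C@@](C/C=C(\C)CCC=C(C)C)(C[C@@H](CC=C(C)C)C1(C)C)C2=O
F4 | step 6 | phlorisobutyrophenone (purchased) | CC(C)C(=O)c1c(O)cc(O)cc1O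
F5 | step 6 | 3-[(R)-lavandulyl]phlorisobutyrophenone | CC(C)C(=O)c1c(O)cc(O)c(C[C@H](C(C)=C)CC=C(C)C)c1O
F6 | step 6 | 3-[(R)-lavandulyl]-5-prenylphlorisobutyrophenone | CC(C)C(=O)c1c(O)c(CC=C(C)C)c(O)c(C[C@H](C(C)=C)CC=C(C)C)c1O
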